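Ring atoms are numbered C1 (CH–OMe), C2 (=CH), C3 (=C, carrying C7H2–O), C4 (CH–OH), C5 (CH–OBz), C6 (CH–OH); O1, O4, O5, O6 and O7 are the oxygens on C1, C4, C5, C6 and C7. Compound numbers: 1 furfuryl acetate, 2 vinylene carbonate, 3 racemic endo cycloadduct, 4 methanol, 5 racemic ring-opened cyclohexenol, 6 (1S)-camphanic chloride, 7 camphanate of the wanted enantiomer, 8 tetrol, 9 benzoyl chloride, 10 tin acetal (not isolated), 11 target.

## Analysis of the target

Target 11 is a cyclohex-2-ene with oxygen on four contiguous sp3 carbons (C1, C6, C5, C4) and a benzoyloxymethyl branch (C7) on the alkene carbon C3. The stereocenters are C1 (S), C4 (R), C5 (R) and C6 (R) in this numbering. O1, O4 and O5 lie on one face and O6 on the other, so C1/C6 and C6/C5 are trans and C5/C4 is cis. In the preferred half-chair O1, O5 and O6 are equatorial and the allylic O4 is pseudoaxial, which is the substitution pattern of a β-galactopyranoside whose ring oxygen has been replaced by the alkene CH. The allylic C1–OMe, C4–OH and C7–OBz bonds can ionise under acid, and the O5 benzoate sits between two free hydroxyls and can migrate under base, so the benzoates should be introduced last and under near-neutral conditions. The difficulty is that five oxygens must play four different roles (one methyl ether, one primary and one secondary benzoate, two free secondary alcohols) on a ring with no cheap chiral-pool match. The strategy rests on this feature: C3 and C6 stand 1,4 across the ring, C6 carries an oxygen, C3 is an allylic carbon, and C4 and C5 between them carry cis oxygens that are both trans to O6. That is the pattern of a 7-oxabicyclo[2.2.1]heptene made from a furan and a cis-enediol equivalent, in which the bridge oxygen is O6 and its second bond, to C3, is a leaving group for an SN2' opening that creates the C2=C3 alkene and places the methoxy group on C1.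

## Retrosynthetic reasoning

**11 to 8 and 9.** The two ester C(=O)–O bonds at O5 and O7 are cut first, giving tetrol 8 and two equivalents of benzoyl chloride 9. They are cut here because a benzoate flanked by free hydroxyls is the most migration-prone part of 11 and should not be carried through basic steps. The forward reaction has to pick O5 and O7 out of four hydroxyls. A tin acetal (10) is used because 8 has the galactoside-like arrangement in which tin activation favours the equatorial oxygen of the cis-diol, and the primary allylic hydroxyl is the most reactive of the rest.

**8 to 7, and 7 to 5 and 6.** All acyl groups are removed in one transesterification, so 8 comes from a precursor in which O4/O5 are tied as a cyclic carbonate, O7 is an acetate and O6 carries an acyl group. That O6 acyl group is chosen to be enantiopure: cutting the O6–C(=O) bond of 7 gives racemic alcohol 5 and camphanic chloride 6. O6 is the only free hydroxyl of 5 and sits directly on a stereocenter, so this is the first point where a covalent resolution has a good handle, and the resolving group leaves in the deprotection that is needed anyway. The ring opening before it is therefore run on the racemate with an achiral ligand. A chiral catalyst would have to distinguish the enantiomers of an unsymmetrical substrate that can open at either bridgehead, which is harder to predict.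

**5 to 3 and 4.** The C1–OMe bond is cut and O6 is reconnected to C3, with the alkene moved back from C2=C3 to C1=C2. This is the reverse of an SN2' opening of the oxygen bridge of 3 by methanol 4. It is made here because one event differentiates O6 (free hydroxyl) from O1 (methyl ether), creates the trisubstituted alkene bearing C7, and fixes C1 trans to C6 by its mechanism. The forward reaction needs cleavage at the substituted bridgehead C3 and anti delivery of methanol; a rhodium-catalysed alcoholysis of the strained bridged allylic ether does both.

**3 to 1 and 2.** The C3–C4 and C5–C6 bonds are cut together, a retro-Diels–Alder step to furfuryl acetate 1 and vinylene carbonate 2. No other pair of bonds removes the carbocycle while leaving two commercial compounds that already contain all seven carbons and four of the five oxygens. The forward cycloaddition has to give the endo adduct, because only there are O4 and O5 anti to the bridge oxygen that becomes O6.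

## Alternatives that were turned down

**Alternative 1:** Disconnection: the C1–O and C4–O bonds, traced back to a peroxide bridge laid across the termini of the C2-symmetric, silyl-protected trans-diol diene A2. Forward key step: a dye-sensitised photooxygenation, a [4+2] addition that closes the peroxide-bridged bicycle A1.
- For it: the twofold axis of A2 makes its two faces equivalent, so one endoperoxide forms with the cis O1/O4 pair, the trans O5/O6 pair and the absolute configuration all in place. There is no endo/exo question and no resolution. On stereocontrol in the ring-forming event it is stronger than the chosen route.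
- Against it: A1 has no C7, and C2 and C3 are plain CH groups. The peroxide must be cleaved unsymmetrically so that one oxygen becomes the C1 methyl ether and the other the C4 hydroxyl. C7 must then be added at C3 through an enone, and the C4 carbonyl reduced again with control. A2 itself needs a multi-step enantioselective preparation.
- Comparison: the chosen route gives up built-in absolute control and pays with a resolution. In return it has every carbon, the C7 branch and four of the five oxygens in place after one step from two commercial compounds, and O1 and O6 are told apart by the mechanism of the bridge opening.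

**Alternative 2:** Disconnection: the C1–C2 bond, formed between sugar C1 and sugar C6 of the methyl hex-5-enopyranoside A4. Forward key step: a chlorotitanium alkoxide Lewis acid (tetravalent titanium) cleaves the ring O–C1 bond, and the titanium enolate recloses on the methoxy-stabilised cation to give cyclohexanone A3 with the glycosidic methoxy group kept (a Ferrier-type carbocyclisation).
- For it: C4, C5 and C6 come from the chiral pool with fixed absolute configuration, and the C1 methoxy group is present from the start. No resolution is needed; on these points it is as strong as or stronger than the chosen route.
- Against it: comparing configurations shows that A4 must belong to the L-galacto (equally D-altro) series. The cheap natural hexoses do not supply it, and the D-galacto series would give the enantiomer. A3 has a CH2 at C2, a ketone at C3 and no C7, so one carbon must be added at C3 and the C2=C3 alkene introduced regioselectively. Enolisation toward C2 puts the C1 methoxy group β to the carbonyl, where it is easily lost by elimination. C1 passes through an open oxocarbenium ion, so its configuration is not secured by the starting anomer. Benzyl ethers cannot be removed by hydrogenolysis once the alkene is present.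
- Comparison: counting sugar protection, 6-iodination and elimination, the rearrangement, homologation, alkene formation, deprotection and benzoylation, this is roughly twice as long as the five steps chosen. The chosen route creates the alkene and the C7 branch in their final positions directly.

**Alternative 3:** Disconnection: the C5–O and C6–O bonds of an oxirane on the dearomatised quinone monoketal A6. Forward key step: nucleophilic epoxidation of the unsubstituted enone double bond by a bulky hydroperoxide anion under control of a tartrate ester, giving epoxy enone A5 as one enantiomer.
- For it: all seven carbons including C7 are present. Absolute configuration comes from a chiral reagent, so no resolution is needed. The epoxide would let a benzoate open C5 (α to the ketone) with inversion, which gives the O5 benzoate and the trans C5/C6 pair regiospecifically. That is stronger than selecting O5 among hydroxyls.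
- Against it: C1 (ketal) and C4 (ketone) are at the wrong oxidation level. C4 needs a diastereoselective reduction, and C1 needs reductive conversion of a dimethyl ketal into one methyl ether of defined configuration. Three stereocenters (C1, C4, C5) are therefore set one at a time on a base- and acid-sensitive epoxy enone, and the epoxidation must also choose between two enone double bonds.
- Comparison: the chosen route sets C3–C6 relative to each other in one cycloaddition and C1 by a stereospecific SN2' step, with no redox adjustment. It has to separate enantiomers and rely on regioselective acylation at the end.

Key step: step 1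

Remarks on the chemistry: 3 and 5 are racemates, and their names and SMILES show the enantiomer that is carried on to 11. Tin acetal 10 is written as the monomeric 4,5-O-stannylene; such acetals aggregate and tin can also reach O7, but both placements activate the same two acylation sites.

## Route

Step 1
Reactants: 1 furfuryl acetate; 2 vinylene carbonate
Product: 3 rac-endo-1-(acetoxymethyl)-7-oxabicyclo[2.2.1]hept-5-ene-2,3-diyl carbonate, (1RS,2SR,3SR,4RS), carbonate ring anti to the oxygen bridge
Conditions: 1 (3 equiv), 2 (1 equiv), neat, 2,6-di-tert-butyl-4-methylphenol (1 mol%), sealed tube, 125 °C, 48 h; SiO2 chromatography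
Reagents that add atoms: vinylene carbonate (2), O=C1OC=CO1
Why: Thermal Diels–Alder reaction, a concerted suprafacial [4+2] cycloaddition in which the two furan carbons flanking the ring oxygen (future C3 and C6) bond to the two alkene carbons of 2 (future C4 and C5); the closest known reaction type is the thermal addition of vinylene carbonate to furan and simple 2-substituted furans, which gives isolable 7-oxanorbornene carbonates. The carbocycle C1–C6 is closed by this intermolecular cycloaddition, with both sigma bonds (C3–C4 and C5–C6) formed in one step and the furan oxygen left as the one-atom bridge, not by cyclisation of a chain. C3 and C6 are fixed relative to each other because the diene reacts on one face, so the bridge oxygen is on the same side at both bridgeheads. C4 and C5 are cis because the Z geometry of 2 is retained. Their relation to the bridge is set by the endo transition state, in which the carbonate ring lies under the diene and ends anti to the bridging oxygen. Orientation is not an issue because 2 is symmetric. The step needs endo over exo selectivity, which rests on the kinetic endo preference of this compact cyclic dienophile and on using the lowest temperature that gives conversion so that cycloreversion does not equilibrate the adducts; the minor mode of addition is removed on silica. No absolute control is possible, so 3 is racemic and the enantiomers are separated in step 3.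

Step 2
Reactants: 3 rac-endo cycloadduct; 4 methanol
Product: 5 rac-[(3aS,4R,5S,7aR)-4-hydroxy-5-methoxy-2-oxo-3a,4,5,7a-tetrahydro-1,3-benzodioxol-7-yl]methyl acetate (C1–OMe, C2=C3 bearing C7H2OAc, O4/O5 cyclic carbonate cis to OMe, C6–OH trans to both neighbours)
Conditions: [Rh(cod)Cl]2 (2.5 mol%), Fe(C5H4PPh2)2 (dppf, 6 mol%), Bu4NI (10 mol%), MeOH/THF 1:1, 70 °C
Reagents that add atoms: methanol (4), CO
Why: Rhodium-catalysed SN2' alcoholysis of an oxabicyclic alkene: the dppf complex of monovalent rhodium binds the exo face, inserts into the strained allylic C3–O bond with retention to give an alkoxo(allyl) complex of trivalent rhodium, and methanol adds to the remote allyl terminus C1 on the face opposite the metal, so the alkene moves to C2=C3, O6 is released as the hydroxyl and C1–OMe is set trans to C6–OH while C4, C5 and C6 are untouched. Cleavage at C3–O rather than C6–O is expected because it gives the more substituted allyl and lets methanol enter at the unhindered CH terminus C1 instead of next to a quaternary carbon. The medium is neutral, so the acetate and the carbonate should survive.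

Step 3
Reactants: 5 racemic cyclohexenol; 6 (1S)-(–)-camphanic chloride
Product: 7 the O6 (1S)-camphanoyl ester of the (3aS,4R,5S,7aR) enantiomer of 5, as a single diastereomer
Conditions: 6 (1.3 equiv), Et3N (2 equiv), 4-(dimethylamino)pyridine (0.2 equiv), CH2Cl2, 0 °C to rt; diastereomers separated on SiO2, then crystallisation
Reagents that add atoms: (1S)-(–)-camphanic chloride (6), ClC(=O)[C@@]12CC[C@@](C)(C(=O)O1)C2(C)C
Why: Acylation of the only free hydroxyl (O6) with an enantiopure acid chloride turns the racemate into two diastereomeric esters with different physical properties, a classical resolution through covalent diastereomers of the kind routinely used for cyclitols. No ring stereocenter is touched, the acid chloride has no epimerisable centre, and each ester can be assigned by X-ray analysis against the known camphanoyl unit.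

Step 4
Reactants: 7 camphanate
Product: 8 (1S,2R,3R,6S)-4-(hydroxymethyl)-6-methoxycyclohex-4-ene-1,2,3-triol (the tetrol with O4, O5, O6 and O7 free)
Conditions: NaOMe (0.3 equiv), MeOH, 0 to 40 °C; Dowex 50W (H+ form), filter, evaporate
Reagents that add atoms: none
Why: Base-catalysed transesterification (Zemplén conditions) passes the acetyl, carbonyl and camphanoyl groups to methanol and frees O4, O5, O6 and O7 in one operation. Only acyl C–O bonds are broken, so all four stereocenters are retained, and the allylic methyl ether is inert to methoxide.

Step 5
Reactants: 8 tetrol; 9 benzoyl chloride
Product: 11 [(3S,4R,5R,6R)-5-(benzoyloxy)-4,6-dihydroxy-3-methoxycyclohex-1-en-1-yl]methyl benzoate (the target), via 4,5-O-dibutylstannylene acetal 10 (not isolated)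
Conditions: Bu2SnO (1.1 equiv), MeOH, reflux; evaporate; BzCl (2.1 equiv), Et3N (1.1 equiv), 1,4-dioxane, 0 °C to rt
Reagents that add atoms: benzoyl chloride (9), O=C(Cl)c1ccccc1
Why: Tin-acetal-directed regioselective acylation: 8 is the carbocyclic counterpart of a methyl β-galactopyranoside (O4 pseudoaxial and allylic, O5 and O6 equatorial, O7 primary), and dibutylstannylene activation of such polyols directs an acyl chloride to the equatorial oxygen of the cis-diol, here O5. The primary allylic O7 is the most reactive remaining hydroxyl and takes the second equivalent with Et3N as acid scavenger, while the pseudoaxial O4 and the doubly flanked O6 should stay free; the cold, near-neutral conditions limit benzoyl migration and no stereocenter is affected.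

## Compound list

1 | furfuryl acetate (furan-2-ylmethyl acetate) | CC(=O)OCc1ccco1 | starting material
2 | vinylene carbonate (1,3-dioxol-2-one) | O=C1OC=CO1 | starting material
3 | rac-endo-1-(acetoxymethyl)-7-oxabicyclo[2.2.1]hept-5-ene-2,3-diyl carbonate, (1RS,2SR,3SR,4RS); enantiomer carried forward drawn | C1=C[C@@]2(COC(C)=O)[C@H]3OC(=O)O[C@H]3[C@@H]1O2 | intermediate
4 | methanol | CO | starting material
5 | rac-[(3aS,4R,5S,7aR)-4-hydroxy-5-methoxy-2-oxo-3a,4,5,7a-tetrahydro-1,3-benzodioxol-7-yl]methyl acetate; enantiomer carried forward drawn | CO[C@H]1C=C(COC(C)=O)[C@H]2OC(=O)O[C@H]2[C@@H]1O | intermediate
6 | (1S)-(–)-camphanic chloride, (1S,4R)-4,7,7-trimethyl-3-oxo-2-oxabicyclo[2.2.1]heptane-1-carbonyl chloride | ClC(=O)[C@@]12CC[C@@](C)(C(=O)O1)C2(C)C | starting material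
7 | O6 (1S,4R)-camphanoyl ester of the (3aS,4R,5S,7aR) enantiomer of 5 | CO[C@H]1C=C(COC(C)=O)[C@H]2OC(=O)O[C@H]2[C@@H]1OC(=O)[C@@]34CC[C@@](C)(C(=O)O3)C4(C)C | intermediate
8 | (1S,2R,3R,6S)-4-(hydroxymethyl)-6-methoxycyclohex-4-ene-1,2,3-triol | CO[C@H]1C=C(CO)[C@@H](O)[C@@H](O)[C@@H]1O | intermediate
9 | benzoyl chloride | O=C(Cl)c1ccccc1 | starting material
10 | 4,5-O-dibutylstannylene acetal of 8 (tin bridging O4 and O5) | CO[C@H]1C=C(CO)[C@@H](O[Sn]2(CCCC)CCCC)[C@@H](O2)[C@@H]1O | intermediate (not isolated)
11 | [(3S,4R,5R,6R)-5-(benzoyloxy)-4,6-dihydroxy-3-methoxycyclohex-1-en-1-yl]methyl benzoate | CO[C@H]1C=C(COC(=O)c2ccccc2)[C@@H](O)[C@@H](OC(=O)c2ccccc2)[C@@H]1O | target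

## Step count and least certain steps

Total step count: 5. Longest linear sequence: 5 steps (1 and 2 to 11). The resolution in step 3 discards the half of the material that belongs to the other enantiomeric series.

**Step 1 (key step).** The most likely failure is a low return of the endo adduct: the endo preference of this dienophile towards furans is modest, cycloreversion at the temperature needed can erode it, and the dienophile can polymerise. Fallback (sets out from 1, rejoins at 3): the stereochemistry at C4 and C5 is set by hydride delivery instead of by the cycloaddition. Compound 1 is heated with 4,5-dichloro-1,3-dioxol-2-one, a dienophile of the same shape that serves as a 1,2-dione equivalent, to give 1-(acetoxymethyl)-2,3-dichloro-7-oxabicyclo[2.2.1]hept-5-ene-2,3-diyl carbonate F1 as an endo/exo mixture that is used as such. Buffered hydrolysis (NaHCO3, aqueous dioxane) gives (2,3-dioxo-7-oxabicyclo[2.2.1]hept-5-en-1-yl)methyl acetate F2. NaBH4 in MeOH at –40 °C attacks both carbonyls from the exo face, syn to the oxygen bridge, and gives (endo,endo-2,3-dihydroxy-7-oxabicyclo[2.2.1]hept-5-en-1-yl)methyl acetate F3, which 1,1'-carbonyldiimidazole closes to 3. This removes the endo/exo question but not the sluggishness of furan cycloadditions.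

**Step 2.** Three things may go wrong:
- slow insertion, because the bridged ether is not benzo-fused and C3 carries two electron-withdrawing β-oxygen substituents;
- insertion into the C6–O bond instead, which would give the regioisomeric tertiary alcohol;
- further ionisation of the newly allylic C4 carbonate or C7 acetate by the same catalyst.

Fallback (sets out from 3, rejoins at 5): a cationic opening with BF3·OEt2 in MeOH/CH2Cl2 from –20 °C to rt. The Lewis acid complexes the bridge oxygen, the tertiary allylic C3–O bond ionises, and methanol is captured at the less hindered terminus C1 anti to the complexed O6. Facial selectivity is less secure than in the metal-catalysed path, so a C1-epimeric by-product may have to be separated.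

**Step 3.** The two diastereomeric camphanates may fail to separate on silica or by crystallisation, since the resolving group sits on a hindered hydroxyl and may differentiate the two ring enantiomers only weakly. Fallback (sets out from 5, rejoins at 8): an enzymatic kinetic resolution. Racemic 5 is treated with vinyl acetate and Burkholderia cepacia lipase in tert-butyl methyl ether at 35 °C to about half conversion. The sense of the enzyme's preference cannot be predicted with confidence for a carbinol flanked on both sides by oxygenated carbons, but either outcome is usable. The material of the target series is collected either as unreacted, enantiomerically enriched 5 or as its O6 acetate, [(3aR,4R,5S,7aR)-4-acetoxy-5-methoxy-2-oxo-3a,4,5,7a-tetrahydro-1,3-benzodioxol-7-yl]methyl acetate F4, and both give 8 under the conditions of step 4.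

**Step 5.** Regiocontrol may be incomplete (acylation at O4 or O6, or a third benzoylation), and the O5 benzoate may migrate to a neighbouring free hydroxyl during work-up. Fallback (sets out from 8, rejoins at 11): two separate acylations with boron instead of tin activation. BzCl (1.05 equiv) with 2,4,6-collidine in CH2Cl2/DMF at –40 °C benzoylates only the primary allylic hydroxyl and gives [(3S,4S,5R,6R)-4,5,6-trihydroxy-3-methoxycyclohex-1-en-1-yl]methyl benzoate F5. Catalytic Ph2BOCH2CH2NH2 (2-aminoethyl diphenylborinate, 10 mol%) with BzCl and iPr2NEt in MeCN at rt then binds the cis O4/O5 diol as a borinate and directs the second benzoyl group to the equatorial O5, giving 11.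

## Further compounds

F1 | step 1 | 1-(acetoxymethyl)-2,3-dichloro-7-oxabicyclo[2.2.1]hept-5-ene-2,3-diyl carbonate (racemic, endo/exo mixture, configuration at the chlorinated carbons left open) | C1=C[C@@]2(COC(C)=O)C3(Cl)OC(=O)OC3(Cl)[C@@H]1O2
F2 | step 1 | (2,3-dioxo-7-oxabicyclo[2.2.1]hept-5-en-1-yl)methyl acetate (racemic) | C1=C[C@@]2(COC(C)=O)C(=O)C(=O)[C@@H]1O2
F3 | step 1 | (endo,endo-2,3-dihydroxy-7-oxabicyclo[2.2.1]hept-5-en-1-yl)methyl acetate (racemic) | C1=C[C@@]2(COC(C)=O)[C@@H](O)[C@@H](O)[C@@H]1O2
F0 | step 2 | none | none
F4 | step 3 | [(3aR,4R,5S,7aR)-4-acetoxy-5-methoxy-2-oxo-3a,4,5,7a-tetrahydro-1,3-benzodioxol-7-yl]methyl acetate (O6 acetate of the target-series enantiomer of 5) | CO[C@H]1C=C(COC(C)=O)[C@H]2OC(=O)O[C@H]2[C@@H]1OC(C)=O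
F5 | step 5 | [(3S,4S,5R,6R)-4,5,6-trihydroxy-3-methoxycyclohex-1-en-1-yl]methyl benzoate | CO[C@H]1C=C(COC(=O)c2ccccc2)[C@@H](O)[C@@H](O)[C@@H]1O
A1 | alternative 1 | 7,8-bis(tert-butyldimethylsilyloxy)-2,3-dioxabicyclo[2.2.2]oct-5-ene (trans-disilyloxy, single enantiomer) | O1O[C@H]2C=C[C@@H]1[C@@H](O[Si](C)(C)C(C)(C)C)[C@@H]2O[Si](C)(C)C(C)(C)C
A2 | alternative 1 | (5R,6R)-5,6-bis(tert-butyldimethylsilyloxy)cyclohexa-1,3-diene | C1=CC=C[C@@H](O[Si](C)(C)C(C)(C)C)[C@@H]1O[Si](C)(C)C(C)(C)C
A3 | alternative 2 | 2,3,4-tris(benzyloxy)-5-methoxycyclohexan-1-one (stereoisomer matching C1, C4, C5 and C6 of the target) | CO[C@H]1CC(=O)[C@@H](OCc2ccccc2)[C@@H](OCc2ccccc2)[C@@H]1OCc1ccccc1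
A4 | alternative 2 | methyl 2,3,4-tri-O-benzyl-6-deoxyhex-5-enopyranoside of the L-galacto (equally D-altro) series, 1,2-trans anomer | CO[C@H]1OC(=C)[C@@H](OCc2ccccc2)[C@@H](OCc2ccccc2)[C@@H]1OCc1ccccc1
A5 | alternative 3 | 5,6-epoxy-2-(tert-butyldimethylsilyloxymethyl)-4,4-dimethoxycyclohex-2-en-1-one (single enantiomer) | COC1(OC)C=C(CO[Si](C)(C)C(C)(C)C)C(=O)[C@@H]2O[C@H]12
A6 | alternative 3 | 2-(tert-butyldimethylsilyloxymethyl)-4,4-dimethoxycyclohexa-2,5-dien-1-one | COC1(OC)C=CC(=O)C(CO[Si](C)(C)C(C)(C)C)=C1
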